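Labels used throughout: ring A = C8=C9–C10–C17H2–C18H2 (cyclopentene); ring B = C9–C10=C11(CO2Me)–C12–C13; ring C = C4–C5–C6–C7–C8=C9–C13 (cycloheptene); ring D = N–C14–C13–C4–C5–C15 (piperidine); ring E = O–C1(OH)(Et)–C2–C3–C4–C16 (lactol).
Ring E opens to the δ-hydroxy ketone; quaternary C4 goes back to a bridging C4 ketone (methoxymethylenation, hydroxymethylation with CH2O from the ring C face, olefination, hydrogenation); ring D goes back to an aza-Michael addition of the C14 methylamine to a C5 exo-methylene ketone.
Rings B and A are cut in one operation: C9–C10 by 1,2-addition of a C10 alkenylchromium to a C9 ketone, then C17–C18 by conrotatory 4π electrocyclisation of the pentadienyl cation C18=C8–C9(+)–C10=C17 that the carbinol releases in acid; loss of the C11 proton gives the dienoate.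
Enabling feature: C9 is the one carbon shared by rings A, B and C and sits between sp2 C8 and C10, which carry the two CH2 groups (C18, C17) of ring A, so ring A is a cyclised pentadienyl cation centred on a former ketone carbon and held U-shaped by rings B and C; the C4 ketone that rings D and E need is the mirror twin of C9, so the precursor is a prochiral 2,2-disubstituted 4,7-dimethylidenecycloheptane-1,3-dione and the chromium addition, steered by a chiral ligand, sets C13, from which C5, C4 and C1 follow by substrate control.
Ring order: C (bought as cycloheptane-1,3-dione), then B and A together, then D, then E; the precursor comes from the dione by C-propargylation, amidomethylation, carbonylation to an allenoate, HI addition and double α-methylenation.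

Key step: step 8

Assumption: the hemiketal carbon C1 equilibrates through the open hydroxy ketone, and the configuration drawn is taken to be the thermodynamic one (axial OH, equatorial ethyl, C13 equatorial on ring E).
Remark: the C11 centre made in step 6 is racemic and is erased in step 8, and the carbinol centre C9 made in step 8 is transient; both are left unspecified in the SMILES.
Remark: which enantiomer of the chiral ligand in step 8 delivers the C13 configuration shown has to be established in the first experiments.

Step 1
Reactants: 1 N-methyl-2,2,2-trifluoroacetamide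
Product: 2 2,2,2-trifluoro-N-(hydroxymethyl)-N-methylacetamide
Conditions: (CH2O)n, K2CO3 (cat.), THF, 50 °C
Reagents that add atoms: formaldehyde (from paraformaldehyde) C=O
Why: Base-catalysed N-hydroxymethylation of a secondary amide by formaldehyde should give the stable amidomethylating agent needed for a Tscherniac–Einhorn-type reaction.

Step 2
Reactants: 3 4-chlorobut-2-yn-1-ol
Product: 4 4-chlorobut-2-yn-1-yl methyl carbonate
Conditions: ClCO2Me, pyridine, CH2Cl2, 0 °C
Reagents that add atoms: methyl chloroformate COC(=O)Cl
Why: Acylation of the primary propargylic alcohol installs the carbonate that later serves as leaving group in the palladium-catalysed carbonylation, while the propargylic chloride stays as the alkylating end.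

Step 3
Reactants: 5 cycloheptane-1,3-dione; 4 4-chlorobut-2-yn-1-yl methyl carbonate
Product: 6 4-(2,7-dioxocycloheptyl)but-2-yn-1-yl methyl carbonate
Conditions: K2CO3, KI (cat.), H2O/THF, 40 °C
Reagents that add atoms: none
Why: C-alkylation of the cyclic 1,3-dione enolate by the propargylic chloride (iodide catalysis; water favours C- over O-alkylation) should attach C12 together with the masked C11–C10–C17 unit, the carbonate being inert here.

Step 4
Reactants: 6 4-(2,7-dioxocycloheptyl)but-2-yn-1-yl methyl carbonate; 2 2,2,2-trifluoro-N-(hydroxymethyl)-N-methylacetamide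
Product: 7 4-[1-({methyl(trifluoroacetyl)amino}methyl)-2,7-dioxocycloheptyl]but-2-yn-1-yl methyl carbonate
Conditions: CF3SO3H (10 mol %), CH2Cl2, 0 °C to rt
Reagents that add atoms: none
Why: The acid-generated N-acyliminium ion should be captured at carbon by the enol of the 2-substituted dione (Tscherniac–Einhorn/Mannich-type amidoalkylation, O-attack being reversible), giving the achiral quaternary C13 with a nitrogen group that is neither basic nor prone to retro-Mannich loss.

Step 5
Reactants: 7 4-[1-({methyl(trifluoroacetyl)amino}methyl)-2,7-dioxocycloheptyl]but-2-yn-1-yl methyl carbonate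
Product: 8 methyl 2-{[1-({methyl(trifluoroacetyl)amino}methyl)-2,7-dioxocycloheptyl]methyl}buta-2,3-dienoate
Conditions: Pd(OAc)2 (5 mol %), PPh3, CO (5 bar), MeOH/THF, 45 °C
Reagents that add atoms: carbon monoxide [C-]#[O+]; methanol CO
Why: Zerovalent palladium should ionise the propargylic carbonate in SN2′ fashion to an allenylpalladium species, and CO insertion with methanolysis gives the 2-substituted buta-2,3-dienoate (the known carbonylation of propargylic carbonates), which places the ester on C11 under neutral conditions.

Step 6
Reactants: 8 methyl 2-{[1-({methyl(trifluoroacetyl)amino}methyl)-2,7-dioxocycloheptyl]methyl}buta-2,3-dienoate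
Product: 9 methyl 3-iodo-2-{[1-({methyl(trifluoroacetyl)amino}methyl)-2,7-dioxocycloheptyl]methyl}but-3-enoate (both C11 epimers)
Conditions: NaI, AcOH, rt
Reagents that add atoms: sodium iodide [Na+].[I-]
Why: Conjugate addition of iodide to the central allene carbon C10 and kinetic α-protonation (the known hydrohalogenation of 2,3-allenoates to 3-halo-3-enoates) should give the 2-iodoalkene C10(I)=C17H2 needed for chromium insertion.

Step 7
Reactants: 9 methyl 3-iodo-2-{[1-({methyl(trifluoroacetyl)amino}methyl)-2,7-dioxocycloheptyl]methyl}but-3-enoate
Product: 10 methyl 3-iodo-2-{[1-({methyl(trifluoroacetyl)amino}methyl)-3,6-dimethylidene-2,7-dioxocycloheptyl]methyl}but-3-enoate (symmetrical bis-enone; both C11 epimers)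
Conditions: (CH2O)n, PhNHMe·CF3CO2H, THF, reflux
Reagents that add atoms: formaldehyde (from paraformaldehyde, two equivalents) C=O
Why: Two-fold Mannich condensation–elimination (direct α-methylenation of ketones with formaldehyde and a secondary ammonium trifluoroacetate) can only occur at the two enolisable carbons C5 and C8, so it should install C15 and C18 without breaking the symmetry or creating a stereocentre.

Step 8
Reactants: 10 methyl 3-iodo-2-{[1-({methyl(trifluoroacetyl)amino}methyl)-3,6-dimethylidene-2,7-dioxocycloheptyl]methyl}but-3-enoate
Product: 12 tricyclic dienoate enone (rings A B C; C8=C9–C10=C11–CO2Me; ketone C4; exo-methylene C5=C15; CH2N(Me)COCF3 on C13), via bis-allylic tertiary alcohol 11 (not isolated)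
Conditions: CrCl2 (4 equiv), N-[2-(4-tert-butyl-4,5-dihydro-1,3-oxazol-2-yl)-6-methylphenyl]methanesulfonamide (one enantiomer, of the sense that gives 11), Et3N, NiCl2 (2 mol %), THF, rt; then CF3CO2H (excess), CH2Cl2, 0 °C to rt
Reagents that add atoms: none
Why: Proposed new method: oxidative addition of the C10–I bond to zerovalent nickel and transmetalation should give a C10 alkenyl species of trivalent chromium that adds 1,2 (5-exo-trig, ring B) to one of the two enantiotopic enone carbonyls inside the chiral ligand sphere, which alone sets C13; trifluoroacetic acid then ionises the tertiary bis-allylic alkoxide to the pentadienyl cation C18=C8–C9(+)–C10=C17, which rings B and C hold in the U shape with C17 and C18 in contact, and the thermally allowed conrotatory 4π electrocyclisation closes ring A. The resulting cyclopentenyl cation (C8–C9–C10) should lose the C11 proton to give the ester-conjugated diene, the thermodynamic isomer to which other deprotonation products can return by reprotonation. Closest known reaction types: intramolecular Nozaki–Hiyama–Kishi alkenylation of ketones, ligand-controlled enantioselective Nozaki–Hiyama–Kishi additions to aldehydes, catalytic desymmetrising additions to 2,2-disubstituted cyclic 1,3-diones, and the acid-mediated cyclisation of divinyl carbinols to cyclopentadienes (a Nazarov-type electrocyclisation without the oxygen). Selectivity needed: carbonyl rather than conjugate addition, secured by the organochromium reagent; discrimination of the two enantiotopic carbonyls, asked of the ligand; electrocyclisation rather than elimination or trapping, secured because the charge-bearing carbons C18, C9 and C17 have no β-hydrogen and the trifluoroacetamide and ester oxygens can add only reversibly. What is new is the enantiotopic-ketone-selective chromium addition and its coupling with the cation cyclisation in one flask.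

Step 9
Reactants: 12 tricyclic dienoate enone
Product: 14 tetracyclic amino ketone (rings A to D; N-methyl; bridging ketone C4; C5–H), via free secondary amine 13 (not isolated)
Conditions: K2CO3, MeOH/H2O, rt
Reagents that add atoms: none
Why: Mild basic cleavage of the tertiary trifluoroacetamide frees the methylamine, which should add 6-endo-trig to the C5 exo-methylene ketone (the classical amine-to-enone route to 4-piperidones); the one-carbon bridge C4 can only be spanned cis, so protonation fixes C5 from C13.

Step 10
Reactants: 14 tetracyclic amino ketone
Product: 16 aldehyde (C4–H and C4–CHO; both C4 epimers), via methyl enol ether 15 (not isolated)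
Conditions: Ph3P(CH2OMe)Cl, KN(SiMe3)2, THF, 0 to 50 °C; then 2 M HCl, THF, rt
Reagents that add atoms: (methoxymethyl)triphenylphosphonium chloride [Cl-].COC[P+](c1ccccc1)(c1ccccc1)c1ccccc1; water O
Why: Wittig methoxymethylenation of the hardly enolisable bridging ketone and acid hydrolysis of the enol ether should give the homologous aldehyde, whose C4 configuration does not matter because the centre is re-formed through the enolate in step 11.

Step 11
Reactants: 16 aldehyde
Product: 17 hydroxy aldehyde (quaternary C4; CHO over ring D; CH2OH over ring C)
Conditions: aq. CH2O (37 %), K2CO3, MeOH, 0 °C to rt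
Reagents that add atoms: formaldehyde C=O
Why: Crossed aldol addition of the exocyclic aldehyde enolate to formaldehyde creates quaternary C4, and the small electrophile should approach from the ring C face, which lacks the two axial hydrogens at C14 and C15 that shield the ring D face, so that C16 ends up syn to C9 as in the target.

Step 12
Reactants: 17 hydroxy aldehyde
Product: 18 triethylsilyl ether of 17
Conditions: Et3SiCl, imidazole, CH2Cl2, 0 °C
Reagents that add atoms: chlorotriethylsilane CC[Si](Cl)(CC)CC
Why: Silylation of the primary alcohol should prevent its oxa-Michael closure onto the enone made in the next step.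

Step 13
Reactants: 18 triethylsilyl ether of 17; 19 diethyl (2-oxobutyl)phosphonate
Product: 20 (E)-enone (C4–CH=CH–C(=O)Et; silyl ether retained)
Conditions: NaH, THF, 0 °C to rt
Reagents that add atoms: none
Why: Horner–Wadsworth–Emmons olefination of the non-enolisable aldehyde with the β-keto phosphonate anion should give the (E)-enone that carries C2, C1 and the ethyl group.

Step 14
Reactants: 20 (E)-enone
Product: 23 CNP0192143.3 (target), via saturated ketone silyl ether 21 (not isolated), via open hydroxy ketone 22 (not isolated)
Conditions: H2 (1 atm), RhCl(PPh3)3 (5 mol %), benzene/EtOH, rt; then 1 M HCl, THF, rt; NaHCO3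
Reagents that add atoms: none
Why: RhCl(PPh3)3 should hydrogenate the disubstituted enone C=C but not the tetrasubstituted dienoate, and acid cleavage of the silyl ether lets the δ-hydroxy ketone close to the six-membered hemiketal, whose C1 configuration is set under thermodynamic control (axial OH, equatorial ethyl).

Compound list
1 | N-methyl-2,2,2-trifluoroacetamide | CNC(=O)C(F)(F)F | starting material
2 | 2,2,2-trifluoro-N-(hydroxymethyl)-N-methylacetamide | CN(CO)C(=O)C(F)(F)F | intermediate
3 | 4-chlorobut-2-yn-1-ol | OCC#CCCl | starting material
4 | 4-chlorobut-2-yn-1-yl methyl carbonate | COC(=O)OCC#CCCl | intermediate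
5 | cycloheptane-1,3-dione | O=C1CCCCC(=O)C1 | starting material
6 | 4-(2,7-dioxocycloheptyl)but-2-yn-1-yl methyl carbonate | COC(=O)OCC#CCC1C(=O)CCCCC1=O | intermediate
7 | 4-[1-({methyl(trifluoroacetyl)amino}methyl)-2,7-dioxocycloheptyl]but-2-yn-1-yl methyl carbonate (achiral) | COC(=O)OCC#CCC1(CN(C)C(=O)C(F)(F)F)C(=O)CCCCC1=O | intermediate
8 | methyl 2-{[1-({methyl(trifluoroacetyl)amino}methyl)-2,7-dioxocycloheptyl]methyl}buta-2,3-dienoate (achiral) | COC(=O)C(=C=C)CC1(CN(C)C(=O)C(F)(F)F)C(=O)CCCCC1=O | intermediate
9 | methyl 3-iodo-2-{[1-({methyl(trifluoroacetyl)amino}methyl)-2,7-dioxocycloheptyl]methyl}but-3-enoate (C11 racemic) | COC(=O)C(CC1(CN(C)C(=O)C(F)(F)F)C(=O)CCCCC1=O)C(I)=C | intermediate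
10 | methyl 3-iodo-2-{[1-({methyl(trifluoroacetyl)amino}methyl)-3,6-dimethylidene-2,7-dioxocycloheptyl]methyl}but-3-enoate (C11 racemic; the two enone halves are enantiotopic) | COC(=O)C(CC1(CN(C)C(=O)C(F)(F)F)C(=O)C(=C)CCC(=C)C1=O)C(I)=C | intermediate
11 | bis-allylic tertiary alcohol, not isolated (ring B closed by C9–C10; C9–OH flanked by C8=C18H2 and C10=C17H2; C13 set; C9 and C11 unspecified) | COC(=O)C1C[C@]2(CN(C)C(=O)C(F)(F)F)C(=O)C(=C)CCC(=C)C2(O)C1=C | intermediate
12 | tricyclic dienoate enone (rings A, B, C; C8=C9–C10=C11–CO2Me; ketone C4; C5=C15H2; CH2N(Me)COCF3 on C13, configured as in the target) | COC(=O)C1=C2CCC3=C2[C@@](C1)(CN(C)C(=O)C(F)(F)F)C(=O)C(=C)CC3 | intermediate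
13 | free secondary amine of 12, not isolated (CH2NHMe on C13) | COC(=O)C1=C2CCC3=C2[C@@](C1)(CNC)C(=O)C(=C)CC3 | intermediate
14 | tetracyclic amino ketone (rings A to D; N-methylpiperidine bridged by the C4 ketone; C13 and C5 as in the target) | COC(=O)C1=C2CCC3=C2[C@@]2(C1)CN(C)C[C@@H](CC3)C2=O | intermediate
15 | methyl enol ether, not isolated (C4=CH–OMe; double-bond geometry unspecified) | COC(=O)C1=C2CCC3=C2[C@@]2(C1)CN(C)C[C@@H](CC3)C2=COC | intermediate
16 | aldehyde (C4 bears H and CHO; both C4 epimers) | COC(=O)C1=C2CCC3=C2[C@@]2(C1)CN(C)C[C@@H](CC3)C2C=O | intermediate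
17 | hydroxy aldehyde (quaternary C4: CHO over ring D, CH2OH over ring C) | COC(=O)C1=C2CCC3=C2[C@@]2(C1)CN(C)C[C@@H](CC3)[C@@]2(C=O)CO | intermediate
18 | triethylsilyl ether of 17 | COC(=O)C1=C2CCC3=C2[C@@]2(C1)CN(C)C[C@@H](CC3)[C@@]2(C=O)CO[Si](CC)(CC)CC | intermediate
19 | diethyl (2-oxobutyl)phosphonate | CCOP(=O)(CC(=O)CC)OCC | starting material
20 | (E)-enone (C4–CH=CH–C(=O)CH2CH3 over ring D; CH2OSiEt3 over ring C) | COC(=O)C1=C2CCC3=C2[C@@]2(C1)CN(C)C[C@@H](CC3)[C@@]2(/C=C/C(=O)CC)CO[Si](CC)(CC)CC | intermediate
21 | saturated ketone silyl ether, not isolated | COC(=O)C1=C2CCC3=C2[C@@]2(C1)CN(C)C[C@@H](CC3)[C@@]2(CCC(=O)CC)CO[Si](CC)(CC)CC | intermediate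
22 | open δ-hydroxy ketone, not isolated | COC(=O)C1=C2CCC3=C2[C@@]2(C1)CN(C)C[C@@H](CC3)[C@@]2(CCC(=O)CC)CO | intermediate
23 | CNP0192143.3 (hemiketal; C16H2O over ring C, C3 chain over ring D; OH axial and ethyl equatorial on ring E) | CC[C@]1(O)CC[C@@]2(CO1)[C@@H]1CCC3=C4C(=C(C(=O)OC)C[C@@]42CN(C)C1)CC3 | target

Total steps: 14. Longest linear sequence: 13 steps (from 3 through 4, 6, 7, 8, 9, 10, 12, 14, 16, 17, 18 and 20 to 23).

Steps most likely to fail

Step 8. What may go wrong: too little discrimination between the two enantiotopic carbonyls (the racemic C11 centre may work against the ligand), capture of the pentadienyl cation by oxygen nucleophiles before it cyclises, or proton loss to non-conjugated diene isomers. The fallback sets out from 10 and separates the two events, using known chemistry only. A ligand-free Nozaki–Hiyama–Kishi cyclisation (CrCl2, NiCl2 cat., DMF) would give the tertiary alcohol as a racemate, that is 11 together with the mirror-image alcohol F1, which is isolated. Treatment with TsOH·H2O in CH2Cl2 (acid-mediated cyclisation of a divinyl carbinol, followed by DBU equilibration if diene isomers form) would give 12 together with the mirror-image dienoate F2. Preparative chromatography on a chiral stationary phase then returns to the route at 12.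

Step 7. What may go wrong: incomplete second methylenation, oligomerisation of the exo-methylene enones on heating, or migration of the C10=C17 double bond into conjugation with the ester. The fallback sets out from 9 and builds the methylene groups stepwise under mild conditions. Soft enolisation (Me3SiOSO2CF3, Et3N, CH2Cl2, 0 °C) would give the bis(trimethylsilyl enol ether) F3. Mannich reaction with dimethylmethylideneammonium iodide (Me2N=CH2 I, CH2Cl2, rt) would give the bis(dimethylaminomethyl) diketone F4. N-methylation with MeI would give the bis(trimethylammonium) diiodide F5, and elimination with NaHCO3 in CH2Cl2/H2O directly before use returns to the route at 10.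

Step 11. What may go wrong: attack of formaldehyde from the ring D face (wrong C4 configuration), retro-aldol loss of formaldehyde, or crossed Cannizzaro reduction of the product. The fallback sets out from 16 and introduces the two C4 substituents in the opposite order, so that a preference for the ring D face would lead to the required configuration. Michael addition of 16 to pent-1-en-3-one (pyrrolidine/AcOH enamine catalysis or cat. KOH) would give the keto aldehyde F6 with the 3-oxopentyl chain over ring D and the CHO group over ring C. NaBH(OAc)3 should then reduce only the aldehyde, giving 22, which closes to the hemiketal and returns to the route at 23.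

Further compounds
F1 | step 8 | mirror image of alcohol 11 | COC(=O)C1C[C@@]2(CN(C)C(=O)C(F)(F)F)C(=O)C(=C)CCC(=C)C2(O)C1=C
F2 | step 8 | mirror image of tricyclic dienoate enone 12 | COC(=O)C1=C2CCC3=C2[C@](C1)(CN(C)C(=O)C(F)(F)F)C(=O)C(=C)CC3
F3 | step 7 | bis(trimethylsilyl enol ether) of 9 | COC(=O)C(CC1(CN(C)C(=O)C(F)(F)F)C(O[Si](C)(C)C)=CCCC=C1O[Si](C)(C)C)C(I)=C
F4 | step 7 | bis(dimethylaminomethyl) diketone | COC(=O)C(CC1(CN(C)C(=O)C(F)(F)F)C(=O)C(CN(C)C)CCC(CN(C)C)C1=O)C(I)=C
F5 | step 7 | bis(trimethylammonium) diiodide of F4 | COC(=O)C(CC1(CN(C)C(=O)C(F)(F)F)C(=O)C(C[N+](C)(C)C)CCC(C[N+](C)(C)C)C1=O)C(I)=C.[I-].[I-]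
F6 | step 11 | keto aldehyde (quaternary C4: 3-oxopentyl over ring D, CHO over ring C) | COC(=O)C1=C2CCC3=C2[C@@]2(C1)CN(C)C[C@@H](CC3)[C@]2(C=O)CCC(=O)CC
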